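**Late readings.** At late times the starting material stands at 0% in Monday's run and 0% in Sunday's, yet target stops at 51.8% and 15.1%; Tuesday's stops at 35.9%.

| setting | Monday's | Sunday's | Tuesday's | red | blue |
|---|---|---|---|---|---|
| starting material | 0.10 M | 0.10 M | 0.20 M | 0.10 M | 0.10 M |
| second nucleophile | 0.10 M | 0.40 M | 0.20 M | 0.200 M | 0.200 M |
| gas | 3.7 mM (held) | 3.7 mM (held) | 3.7 mM (held) | 3.7 mM (held) | 3.7 mM (held) |
| temperature | 108 °C | 124 °C | 108 °C | 100 °C | 130 °C |
| remark | run made earlier | run made earlier | run made earlier |  |  |
| time |  |  |  | 6.0 min | 6.0 min |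

- Monday's (time / min: target / %, starting material / %): 0.500: 18.9, 50.2; 1.00: 34.4, 25.2; 2.50: 49.9, 4.0; 6.00: 51.8, 0
- Sunday's (time / s: target / %, starting material / %): 15.0: 9.5, 22.8; 40.0: 14.1, 1.8; 80.0: 12.9, 0.4; 120: 15.1, 0
- Tuesday's (time / min: target / %, starting material / %): 0.500: 10.0, 49.9; 1.00: 21.0, 24.0; 2.50: 31.6, 0.7; 6.00: 35.9, 0

(standard deviation of a reading: 1 percentage point)

- at the start none of the gas is in solution

1. which flask leads in amount of target, in percent of the starting material charged ("all alike" within 1.5 percentage points) (red / blue / all alike)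
2. how much target is there at the end, in percent of the starting material charged: red
3. how much target is there at the end, in percent of the starting material charged: blue

**Steady feed.** Turned into rates, the first target readings give 0.0378 M min⁻¹ on Monday, 0.0400 M min⁻¹ on Tuesday and 0.0380 M min⁻¹ on Sunday, across different charges and temperatures. So we treat target as fed at a steady rate G, which we attribute to the gas entering solution, and we take Monday's value, 0.0378 M min⁻¹, for it.

**Bench rule.** Let k be the first-order constant of the starting material: 1.38 min⁻¹ on Monday and 5.91 min⁻¹ on Sunday. Taking ln k as straight in temperature gives 0.665 min⁻¹ for red and 10.2 min⁻¹ for blue. Feed times lifetime, over the charge c, gives a first answer, the feed ratio σ = G/(kc): 0.568 for red, 0.0370 for blue.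

**Second round.** We put σ back in. It is also the fraction of charge left when the flow from starting material has sunk to the feed. Until then, for ln(1/σ)/k, target grows at G; afterwards the remaining σ can still become target. The gas ceiling, C = σ(1 + ln(1/σ)), is 88.9% for red and 15.9% for blue.

**The border.** The rule needs a short feed, so it ends at σ = 1. Red, at 0.568, lies closer to that border, and blue lies far below red, so in blue we take gas passage as the rate-limiting step for target. We expect blue near its ceiling, red below its own, and red ahead.

**The forecast.** The forecast names blue, with red at 20.5% (17% to 24%) and blue at 26% (20% to 32%), judging that “heat favours target”.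

**The result.** The flasks give red as leader, with red at 49.7% and blue at 14.2%.

    starting material ⇌ intermediate (K = 0.0780, k = 0.0110 s⁻¹, Ea = 116 kJ mol⁻¹, ΔH = −62.0 kJ mol⁻¹)
    first nucleophile + intermediate → target (k = 8600 L mol⁻¹ s⁻¹, Ea = 16.0 kJ mol⁻¹)
    second nucleophile + intermediate → other capture product (k = 85.0 L mol⁻¹ s⁻¹, Ea = 55.0 kJ mol⁻¹)
    gas ⇌ first nucleophile, rate k4*(csat - [first nucleophile]) (kL = 0.270 s⁻¹)
    target ⇌ isomer of the product (K = 0.140, k = 0.0320 s⁻¹, Ea = 98.0 kJ mol⁻¹, ΔH = −35.0 kJ mol⁻¹)
    (constants at 100 °C)

**Same ceiling.** Target and its isomer together reach 15.1% in blue, under its ceiling, and 56.6% in red, further under 88.9%. The second nucleophile does not enter σ, so our reckoning gives the neighbouring flask, red with 0.050 M of it, red's ceiling, 88.9%. That flask holds 70.2% target and 9.82% isomer, together 80.0%.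

Readings and results were generated by integration with made-up constants; scatter was added.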